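The numbers come from no measurement; no experiment stands behind them.

5 questions stood over these 4 flasks, which differ in temperature: which flask gives the most product, and how much each one gives.

| flask | substrate | partner A | partner B | temperature | time |
|---|---|---|---|---|---|
| autumn | 0.10 M | 0.200 M | 0.105 M | 40 °C | 25 min |
| summer | 0.10 M | 0.200 M | 0.105 M | 70 °C | 25 min |
| spring | 0.10 M | 0.200 M | 0.105 M | 55 °C | 25 min |
| dusk | 0.10 M | 0.200 M | 0.105 M | 25 °C | 25 min |

    substrate + partner B → open intermediate (k1 = 0.022 M⁻¹ s⁻¹, Ea1 = 61.0 kJ mol⁻¹)
    partner B + partner A → second intermediate (k2 = 0.018 M⁻¹ s⁻¹, Ea2 = 48.0 kJ mol⁻¹)
    open intermediate + second intermediate → product (k3 = 0.0055 M⁻¹ s⁻¹, Ea3 = 78.0 kJ mol⁻¹)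
    crystals ⇌ product, rate k4*(cs4 - [product]) while solid is left; crystals form when [product] > cs4 (cs4 = 1.9 mM, k4 = 0.010 s⁻¹)
    (constants at 40 °C)

- the flask that comes out highest in amount of product, in percent of the substrate charged, or "all alike" when all lie within 1.5 percentage points (autumn / summer / spring / dusk / all alike)
- product at the end, in percent of the substrate charged, autumn
- product at the end, in percent of the substrate charged, summer
- product at the end, in percent of the substrate charged, spring
- product at the end, in percent of the substrate charged, dusk

- amounts and yields of product count crystals too
- given per volume of solution although it is solid: crystals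
- the constants hold at 40 °C; other temperatures follow from the activation energies

Each product takes one open intermediate and one second intermediate, and each of those costs one partner B. Shared evenly, partner B, the limiting reagent, pays for 0.0525 M of product, which is 52.5% of the substrate charged. In summer it divides between the two routes at a ratio of 1.1 at the start, so I took the two intermediates as equal. Crystals hold product that is counted anyway; the saturation of product changes nothing in the summer count.

In summer, the start rates give partner B a half-life of 0.329 min. I reckoned the coupling of the two intermediates (step 3) as the rate-limiting step, starting at once:

start rate, summer = 12.5 mM min⁻¹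

That rate would use up the whole amount in 4.21 min, much longer than the half-life of partner B. But that rate does not last. In my reckoning both partners in the coupling fall together, so the rate falls as the square of what is left. I named the coupling number, N, as the start rate times the time, divided by the product partner B pays for:

N, summer = 5.94

rate at the end = start rate ÷ 48.2, the square of (1 + N)

average slowing = 6.94

yield = 52.5% × N ÷ (1 + N) = 44.9%

The colder flasks I reckoned the same way, each at its own constant:

autumn: N = 0.433, yield 15.9%

spring: N = 1.70, yield 33.1%

dusk: N = 0.0960, yield 4.60%

So I expected summer to come highest. The dusk figure I held as a high one, since the reckoning starts the coupling at once and at dusk partner B's half-life at the start rates is 5.50 min, a quarter of the 25 min.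

The forecast named summer, with 13% for autumn, 43.5% for summer, 31% for spring and 1.9% for dusk, holding that “the slow, high-barrier coupling step sets the yield”.

The simulation gave 12.3% for autumn, 43.6% for summer, 30.6% for spring and 2.02% for dusk, with summer highest.

My summer figure stood 1.3 percentage points above the result and my dusk figure 2.6 points above it. Left for 250 min, summer reached 47.4%, which is below my cap of 52.5%, with open intermediate at 0% and second intermediate at 0.0102 M. The neighbouring summer flask held 0.026 M of partner B, which scales N down to 1.47. Its cap is 13.0%, so I reckoned 7.74%. That neighbour gave 7.63% of product, with 4.81% of the substrate charged still standing as open intermediate and 0% of its partner B left.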